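Everything rests on ring D, the 2,2-dimethyl-2H-pyran fused to ring B (chromene numbering): its oxygen O1 and its vinylic carbon C4 sit on the adjacent aromatic carbons C8a and C4a, that is, on the O–H and the ortho C–H of a phenol. One operation joins this pair to C3 and C1 of 3-methylbut-2-enal: boron-templated ortho aldol addition forms the C4a–C4 bond, loss of water gives an ortho-quinone methide, and oxa-6π electrocyclisation forms the O1–C2 bond. The precursor is 4-bromo-2-(triisopropylsilyloxy)phenol, with a single free ortho position. The bromochromene is coupled with a 3-iodochromone (rings A and C); transfer hydrogenation with dynamic kinetic resolution, reoxidation and buffered desilylation set the (3R) centre.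

Key step: step 3

Assumption: compounds 1, 4 and 8 are taken as commercial, and the sense of induction in step 7 is assigned by analogy with chroman-4-one, which the (R,R)-TsDPEN ruthenium catalyst reduces to the (R)-alcohol; should the sense prove opposite, the (S,S)-catalyst is used.

Step 1
Reactants: 1 catechol (used in excess)
Product: 2 2-(triisopropylsilyloxy)phenol
Conditions: TIPSCl (limiting), imidazole, CH2Cl2, 0 °C to rt
Reagents that add atoms: triisopropylsilyl chloride, CC(C)[Si](Cl)(C(C)C)C(C)C
Why: Imidazole-promoted silyl ether formation on a symmetric diol with a bulky chlorosilane and excess diol should stop at the mono-ether, and the surplus catechol is washed out with water.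

Step 2
Reactants: 2 2-(triisopropylsilyloxy)phenol
Product: 3 4-bromo-2-(triisopropylsilyloxy)phenol
Conditions: NBS, MeCN, −20 to 0 °C
Reagents that add atoms: N-bromosuccinimide, O=C1CCC(=O)N1Br
Why: Electrophilic aromatic bromination is directed para to the free hydroxyl, the strongest donor, while the bulky and more weakly donating silyloxy group shields its own neighbourhood, so bromine should enter C4.

Step 3
Reactants: 3 4-bromo-2-(triisopropylsilyloxy)phenol; 4 3-methylbut-2-enal
Product: 7 6-bromo-2,2-dimethyl-8-(triisopropylsilyloxy)-2H-chromene, via benzodioxaborin 5 (not isolated), via ortho-quinone methide 6 (not isolated)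
Conditions: PhB(OH)2, AcOH, toluene, reflux, Dean–Stark
Reagents that add atoms: none
Why: The phenol and PhB(OH)2 form an aryloxyboron species that binds the aldehyde and delivers its carbonyl carbon to the ortho carbon through a six-membered transition state (1,2-addition), which gives the 2-phenyl-4H-1,3,2-benzodioxaborin 5 and with it the C4a–C4 bond. Thermal cycloreversion of 5 releases the boron unit, which returns as PhB(OH)2 with the water formed, and leaves the ortho-quinone methide 6, a 1-oxatriene. Thermal disrotatory oxa-6π electrocyclisation of 6 closes the six-membered 2H-pyran ring by forming the O1–C2 bond and restores the aromatic ring. The closest known reaction type is the phenylboronic acid-mediated condensation of phenols with α,β-unsaturated aldehydes to 2H-chromenes, a formal [3+3] annulation. No stereocentre remains, since C2 carries two methyl groups and the transient centre of 5 is lost in the cycloreversion. The step needs ortho carbon attack instead of oxygen or para attack and 1,2- instead of 1,4-addition to the enal: the boron template enforces both, bromine blocks the para position, the silyloxy group blocks the second ortho position, and the acidic medium without free phenoxide should keep the silyl group from migrating.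

Step 4
Reactants: 8 1-(2,4-dihydroxy-6-methoxyphenyl)ethan-1-one
Product: 9 1-[2-hydroxy-6-methoxy-4-(triisopropylsilyloxy)phenyl]ethan-1-one
Conditions: TIPSCl, imidazole, CH2Cl2, 0 °C
Reagents that add atoms: triisopropylsilyl chloride, CC(C)[Si](Cl)(C(C)C)C(C)C
Why: Silyl ether formation is selective for the 4-hydroxyl because the 2-hydroxyl is held in a hydrogen bond to the acetyl carbonyl and is flanked by it.

Step 5
Reactants: 9 1-[2-hydroxy-6-methoxy-4-(triisopropylsilyloxy)phenyl]ethan-1-one
Product: 11 3-iodo-5-methoxy-7-(triisopropylsilyloxy)-4H-chromen-4-one, via enaminone 10 (not isolated)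
Conditions: Me2NCH(OMe)2, toluene, 90 °C; then I2, pyridine, CHCl3, rt
Reagents that add atoms: N,N-dimethylformamide dimethyl acetal, COC(OC)N(C)C; iodine, II
Why: Condensation of the methyl ketone with the formamide acetal gives the enaminone, and iodine then iodinates the enamine carbon while the ortho hydroxyl closes onto the iminium carbon with loss of dimethylamine, the standard enaminone route to 3-iodochromones, in which the protected 4-oxygen cannot be methylated by the acetal.

Step 6
Reactants: 7 6-bromo-2,2-dimethyl-8-(triisopropylsilyloxy)-2H-chromene; 11 3-iodo-5-methoxy-7-(triisopropylsilyloxy)-4H-chromen-4-one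
Product: 13 3-[2,2-dimethyl-8-(triisopropylsilyloxy)-2H-chromen-6-yl]-5-methoxy-7-(triisopropylsilyloxy)-4H-chromen-4-one, via pinacol boronate 12 (not isolated)
Conditions: B2pin2, Pd(dppf)Cl2 (cat.), KOAc, 1,4-dioxane, 85 °C; then 11, aq. K3PO4, 60 °C
Reagents that add atoms: none
Why: Miyaura borylation of the aryl bromide followed in the same flask by Suzuki–Miyaura coupling with the 3-iodochromone, whose C–I bond adds readily to zerovalent palladium, is the standard isoflavone assembly, and the mild phosphate base at moderate temperature is chosen to spare the 7-O-silyl group and the chromone ring.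

Step 7
Reactants: 13 3-[2,2-dimethyl-8-(triisopropylsilyloxy)-2H-chromen-6-yl]-5-methoxy-7-(triisopropylsilyloxy)-4H-chromen-4-one
Product: 15 (3R,4R)-3-[2,2-dimethyl-8-(triisopropylsilyloxy)-2H-chromen-6-yl]-5-methoxy-7-(triisopropylsilyloxy)chroman-4-ol (cis), via racemic isoflavanone 14 (not isolated)
Conditions: RuCl[(R,R)-TsDPEN](p-cymene) (cat.), HCO2H/Et3N (1:1), EtOAc, 40 °C
Reagents that add atoms: none
Why: Noyori–Ikariya asymmetric transfer hydrogenation first reduces the C2=C3 bond of the vinylogous ester by conjugate hydride transfer to the epimerisable ketone 14 and then reduces the carbonyl with dynamic kinetic resolution, in which the (R,R)-catalyst should set C4 as (R), Et3N equilibrates C3 through the enol, and only the epimer that keeps the aryl group away from the incoming hydride reacts quickly, so the cis-(3R,4R)-alcohol should result while the unpolarised chromene alkene stays untouched.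

Step 8
Reactants: 15 (3R,4R)-3-[2,2-dimethyl-8-(triisopropylsilyloxy)-2H-chromen-6-yl]-5-methoxy-7-(triisopropylsilyloxy)chroman-4-ol
Product: 16 (3R)-3-[2,2-dimethyl-8-(triisopropylsilyloxy)-2H-chromen-6-yl]-5-methoxy-7-(triisopropylsilyloxy)chroman-4-one
Conditions: Dess–Martin periodinane, NaHCO3, CH2Cl2, 0 °C
Reagents that add atoms: none
Why: Dess–Martin oxidation under bicarbonate buffering converts the secondary benzylic alcohol into the ketone at low temperature without acid or base strong enough to enolise the α-aryl ketone, so the (R) configuration at C3 from step 7 should be kept while C4 ceases to be a stereocentre.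

Step 9
Reactants: 16 (3R)-3-[2,2-dimethyl-8-(triisopropylsilyloxy)-2H-chromen-6-yl]-5-methoxy-7-(triisopropylsilyloxy)chroman-4-one
Product: 17 (3R)-7-hydroxy-3-(8-hydroxy-2,2-dimethyl-2H-chromen-6-yl)-5-methoxychroman-4-one
Conditions: TBAF, AcOH, THF, 0 °C
Reagents that add atoms: none
Why: Fluoride cleaves both aryl silyl ethers, since phenoxides leave silicon easily, and acetic acid protonates the phenoxides at once, so the medium stays near neutral and the enolisable C3 centre should not epimerise, while the chromene alkene and the methyl ether are inert.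

Compound list
1 | catechol (benzene-1,2-diol) | Oc1ccccc1O | starting material
2 | 2-(triisopropylsilyloxy)phenol | CC(C)[Si](Oc1ccccc1O)(C(C)C)C(C)C | intermediate
3 | 4-bromo-2-(triisopropylsilyloxy)phenol | CC(C)[Si](Oc1cc(Br)ccc1O)(C(C)C)C(C)C | intermediate
4 | 3-methylbut-2-enal | CC(C)=CC=O | starting material
5 | 6-bromo-4-(2-methylprop-1-en-1-yl)-2-phenyl-8-(triisopropylsilyloxy)-4H-1,3,2-benzodioxaborin (racemic, formed in the flask) | CC(C)=CC1OB(c2ccccc2)Oc2c1cc(Br)cc2O[Si](C(C)C)(C(C)C)C(C)C | intermediate
6 | (6Z)-4-bromo-6-(3-methylbut-2-en-1-ylidene)-2-(triisopropylsilyloxy)cyclohexa-2,4-dien-1-one (formed in the flask) | CC(C)=C/C=C1/C=C(Br)C=C(O[Si](C(C)C)(C(C)C)C(C)C)C1=O | intermediate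
7 | 6-bromo-2,2-dimethyl-8-(triisopropylsilyloxy)-2H-chromene | CC1(C)C=Cc2cc(Br)cc(O[Si](C(C)C)(C(C)C)C(C)C)c2O1 | intermediate
8 | 1-(2,4-dihydroxy-6-methoxyphenyl)ethan-1-one | CC(=O)c1c(O)cc(O)cc1OC | starting material
9 | 1-[2-hydroxy-6-methoxy-4-(triisopropylsilyloxy)phenyl]ethan-1-one | CC(=O)c1c(O)cc(O[Si](C(C)C)(C(C)C)C(C)C)cc1OC | intermediate
10 | (E)-3-(dimethylamino)-1-[2-hydroxy-6-methoxy-4-(triisopropylsilyloxy)phenyl]prop-2-en-1-one (formed in the flask) | CN(C)/C=C/C(=O)c1c(O)cc(O[Si](C(C)C)(C(C)C)C(C)C)cc1OC | intermediate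
11 | 3-iodo-5-methoxy-7-(triisopropylsilyloxy)-4H-chromen-4-one | COc1cc(O[Si](C(C)C)(C(C)C)C(C)C)cc2occ(I)c(=O)c12 | intermediate
12 | 2-[2,2-dimethyl-8-(triisopropylsilyloxy)-2H-chromen-6-yl]-4,4,5,5-tetramethyl-1,3,2-dioxaborolane (formed in the flask) | CC1(C)C=Cc2cc(B3OC(C)(C)C(C)(C)O3)cc(O[Si](C(C)C)(C(C)C)C(C)C)c2O1 | intermediate
13 | 3-[2,2-dimethyl-8-(triisopropylsilyloxy)-2H-chromen-6-yl]-5-methoxy-7-(triisopropylsilyloxy)-4H-chromen-4-one | COc1cc(O[Si](C(C)C)(C(C)C)C(C)C)cc2occ(-c3cc(O[Si](C(C)C)(C(C)C)C(C)C)c4c(c3)C=CC(C)(C)O4)c(=O)c12 | intermediate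
14 | racemic 3-[2,2-dimethyl-8-(triisopropylsilyloxy)-2H-chromen-6-yl]-5-methoxy-7-(triisopropylsilyloxy)chroman-4-one (formed in the flask) | COc1cc(O[Si](C(C)C)(C(C)C)C(C)C)cc2c1C(=O)C(c1cc(O[Si](C(C)C)(C(C)C)C(C)C)c3c(c1)C=CC(C)(C)O3)CO2 | intermediate
15 | (3R,4R)-3-[2,2-dimethyl-8-(triisopropylsilyloxy)-2H-chromen-6-yl]-5-methoxy-7-(triisopropylsilyloxy)chroman-4-ol (cis) | COc1cc(O[Si](C(C)C)(C(C)C)C(C)C)cc2c1[C@H](O)[C@H](c1cc(O[Si](C(C)C)(C(C)C)C(C)C)c3c(c1)C=CC(C)(C)O3)CO2 | intermediate
16 | (3R)-3-[2,2-dimethyl-8-(triisopropylsilyloxy)-2H-chromen-6-yl]-5-methoxy-7-(triisopropylsilyloxy)chroman-4-one | COc1cc(O[Si](C(C)C)(C(C)C)C(C)C)cc2c1C(=O)[C@H](c1cc(O[Si](C(C)C)(C(C)C)C(C)C)c3c(c1)C=CC(C)(C)O3)CO2 | intermediate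
17 | (3R)-7-hydroxy-3-(8-hydroxy-2,2-dimethyl-2H-chromen-6-yl)-5-methoxychroman-4-one | COc1cc(O)cc2c1C(=O)[C@H](c1cc(O)c3c(c1)C=CC(C)(C)O3)CO2 | target

Total step count: 9 steps.
Longest linear sequence: 7 steps (steps 1, 2, 3, 6, 7, 8 and 9); steps 4 and 5 form the second branch.

Steps most likely to fail

Step 3. Carbon–carbon bond formation at the ortho position next to a bulky silyloxy group may be slow, so that loss or migration of the silyl group and self-condensation of the enal can compete. The fallback sets out from 3 and returns at 7. O-Alkylation of 3 with 3-chloro-3-methylbut-1-yne (CuCl2 cat., DBU, MeCN, 0 °C) should give 4-bromo-1-[(2-methylbut-3-yn-2-yl)oxy]-2-(triisopropylsilyloxy)benzene F1. Heating F1 in xylene at 140 °C should bring about aromatic Claisen rearrangement to the only free ortho position, [1,5]-hydrogen shift and oxa-6π electrocyclisation, which gives 7.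

Step 7. Hydride transfer to the electron-rich vinylogous ester shielded by the peri methoxy group may be sluggish, the epimerisation may fail to keep pace with the reduction (loss of cis selectivity and of enantiopurity), and the electron-rich benzylic alcohol may ionise. The fallback sets out from 13 and returns at 16, so it also replaces step 8. Conjugate reduction of 13 with LiBH(s-Bu)3 (THF, −78 °C) should give the lithium 2H-chromen-4-olate F2, which is silylated in the same flask with TMSCl to 3-[2,2-dimethyl-8-(triisopropylsilyloxy)-2H-chromen-6-yl]-5-methoxy-7-(triisopropylsilyloxy)-4-(trimethylsilyloxy)-2H-chromene F3. Catalytic enantioselective protonation of F3 with a BINOL-derived chiral N-triflyl thiophosphoramide and phenol as the stoichiometric proton source (toluene, rt), the catalyst enantiomer being chosen for the (R) product, should give 16 directly.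

Step 6. Aqueous base may hydrolyse the 7-O-silyl group, which is a vinylogous silyl ester, and the telescoped sequence may suffer protodeboronation or homocoupling. The fallback sets out from 7 and returns at 13. Bromine–lithium exchange on 7 (n-BuLi, THF, −78 °C) should give [2,2-dimethyl-8-(triisopropylsilyloxy)-2H-chromen-6-yl]lithium F4, and transmetalation with ZnCl2 should give chlorido[2,2-dimethyl-8-(triisopropylsilyloxy)-2H-chromen-6-yl]zinc F5. Negishi coupling of F5 with the α-iodoenone 11 (Pd(PPh3)4 cat., THF, rt) under neutral, water-free conditions should give 13.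

Further compounds
F1 | step 3 | 4-bromo-1-[(2-methylbut-3-yn-2-yl)oxy]-2-(triisopropylsilyloxy)benzene | C#CC(C)(C)Oc1ccc(Br)cc1O[Si](C(C)C)(C(C)C)C(C)C
F2 | step 7 | lithium 3-[2,2-dimethyl-8-(triisopropylsilyloxy)-2H-chromen-6-yl]-5-methoxy-7-(triisopropylsilyloxy)-2H-chromen-4-olate | COc1cc(O[Si](C(C)C)(C(C)C)C(C)C)cc2c1C(O[Li])=C(c1cc(O[Si](C(C)C)(C(C)C)C(C)C)c3c(c1)C=CC(C)(C)O3)CO2
F3 | step 7 | 3-[2,2-dimethyl-8-(triisopropylsilyloxy)-2H-chromen-6-yl]-5-methoxy-7-(triisopropylsilyloxy)-4-(trimethylsilyloxy)-2H-chromene | COc1cc(O[Si](C(C)C)(C(C)C)C(C)C)cc2c1C(O[Si](C)(C)C)=C(c1cc(O[Si](C(C)C)(C(C)C)C(C)C)c3c(c1)C=CC(C)(C)O3)CO2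
F4 | step 6 | [2,2-dimethyl-8-(triisopropylsilyloxy)-2H-chromen-6-yl]lithium | CC1(C)C=Cc2cc([Li])cc(O[Si](C(C)C)(C(C)C)C(C)C)c2O1
F5 | step 6 | chlorido[2,2-dimethyl-8-(triisopropylsilyloxy)-2H-chromen-6-yl]zinc | CC1(C)C=Cc2cc([Zn]Cl)cc(O[Si](C(C)C)(C(C)C)C(C)C)c2O1
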